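The target is cut at C11–C12 and at C15–O. The acyclic C12–C16 segment between the C11 methylene on C9 of ring B (A/B ent-labdane decalin) and the ester oxygen is exactly one isoprene unit. One light-driven, palladium-catalysed operation joins three pieces. The C11 radical released by decarboxylation adds to isoprene, and the derived π-allylpalladium species is captured at C15 by unprotected 30-hydroxytriacontanoic acid. The precursor is the N-hydroxyphthalimide ester of ent-3-hydroxy-13,14,15,16-tetranorlabd-7-en-12-oic acid. It already holds rings A and B, the Δ7 alkene and all four stereocentres (C3, C5, C9, C10), and it comes from andrographolide by degradation.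

Key step: step 10

**Remarks on the chemistry (valid for all steps)**
- Numbering: labdane numbering is used (ring A = C1–C5, C10; ring B = C5–C10). The carboxyl carbon of 11 and 13 leaves as CO2 in step 10, so C12–C16 of 16 all come from isoprene.
- Structure check: the target is (3R,5S,9R,10S,13E), which is the ent-labdane series. These four centres map atom by atom onto C3, C5, C9 and C10 of andrographolide. C4 stops being stereogenic once the C19 oxygen is removed, and the acyl chain has 30 carbons. No structure needed correction.
- Assumption: 30-hydroxytriacontanoic acid (15) is bought as a lipid standard; 1, 12 and 14 are bulk chemicals.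
- Precursor design:
  - An N-acyloxyphthalimide sets free phthalimide anion, which is itself a good nucleophile for π-allylpalladium.
  - The skeleton of 13 is kept, and the unsubstituted imide is chosen on purpose. Its anion is basic enough to be protonated by a carboxylic acid, so 15 is used as the free acid and no base is added.
  - A tetrachlorinated imide would stay anionic. It would also make the active ester more prone to acyl transfer to carboxylate or to the ω-hydroxyl.
  - C3–OH stays free because it is equatorial, shielded by the C4 gem-dimethyl group, and inert in a neutral medium.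

**Route**

Step 1
Reactants: 1 andrographolide
Product: 3 ent-3,19-dihydroxy-8-oxo-13,14,15,16,17-pentanorlabdan-12-oic acid (3R,4R,5S,9S,10R), via keto aldehyde 2 (not isolated)
Conditions: O3, CH2Cl2/MeOH (1:1), −78 °C, until blue; Me2S, −78 °C → rt; concentrate; NaClO2, NaH2PO4, 2-methylbut-2-ene, t-BuOH/H2O, rt
Reagents that add atoms: ozone, O=[O+][O-]; sodium chlorite, [Na+].[O-]Cl=O
Why: Criegee ozonolysis cleaves the 1,1-disubstituted C8=C17 alkene and the lactone-conjugated C12=C13 alkene alike and so removes C17 and C13–C16 in one pass, the Pinnick oxidation then takes only the C12 aldehyde of the crude γ-keto aldehyde to the acid, and C3, C4, C5, C9 and C10 are carried over from 1, the equatorial C9 side chain being the stable epimer next to the new ketone.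

Step 2
Reactants: 3 ent-3,19-dihydroxy-8-oxo-13,14,15,16,17-pentanorlabdan-12-oic acid
Product: 4 methyl ent-3,19-dihydroxy-8-oxo-13,14,15,16,17-pentanorlabdan-12-oate (3R,4R,5S,9S,10R)
Conditions: MeI, K2CO3, DMF, rt
Reagents that add atoms: iodomethane, CI
Why: SN2 O-alkylation of the carboxylate gives the open-chain methyl ester, whereas acid-catalysed esterification of a γ-keto acid could give the cyclic pseudo-ester, and carbonate does not deprotonate the two alcohols.

Step 3
Reactants: 4 methyl ent-3,19-dihydroxy-8-oxo-13,14,15,16,17-pentanorlabdan-12-oate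
Product: 5 methyl ent-3-hydroxy-19-iodo-8-oxo-13,14,15,16,17-pentanorlabdan-12-oate (3R,4S,5S,9S,10R)
Conditions: I2, PPh3, imidazole, PhMe, 85 °C
Reagents that add atoms: iodine, II
Why: In this Appel-type (Garegg–Samuelsson) iodination the primary C19 alcohol forms the alkoxyphosphonium ion faster than the equatorial secondary C3 alcohol, and iodide displaces it on heating without rearrangement, as is usual for neopentyl carbinols; C4 keeps its spatial arrangement because only the C19–O bond breaks.

Step 4
Reactants: 5 methyl ent-3-hydroxy-19-iodo-8-oxo-13,14,15,16,17-pentanorlabdan-12-oate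
Product: 6 methyl ent-3-hydroxy-8-oxo-13,14,15,16,17-pentanorlabdan-12-oate (3R,5S,9S,10R)
Conditions: n-Bu3SnH, AIBN (cat.), PhMe, 80 °C
Reagents that add atoms: none
Why: Radical chain dehalogenation needs no displacement at the hindered carbon: the stannyl radical abstracts iodine, the primary C19 radical takes hydrogen from the stannane, ketone, ester and alcohol are inert, and C4 becomes a gem-dimethyl carbon that is no longer stereogenic.

Step 5
Reactants: 6 methyl ent-3-hydroxy-8-oxo-13,14,15,16,17-pentanorlabdan-12-oate
Product: 7 methyl ent-3-benzoyloxy-8-oxo-13,14,15,16,17-pentanorlabdan-12-oate (3R,5S,9S,10R)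
Conditions: BzCl, pyridine, DMAP (cat.), CH2Cl2, rt → 40 °C
Reagents that add atoms: benzoyl chloride, O=C(Cl)c1ccccc1
Why: DMAP-catalysed acylation covers the hindered equatorial C3 alcohol with retention (only the O–H bond reacts), and a benzoate is chosen because it has no α-hydrogen for the amide base of step 6 and leaves together with the methyl ester in step 8.

Step 6
Reactants: 7 methyl ent-3-benzoyloxy-8-oxo-13,14,15,16,17-pentanorlabdan-12-oate
Product: 9 methyl ent-3-benzoyloxy-8-(trifluoromethylsulfonyloxy)-13,14,15,16,17-pentanorlabd-7-en-12-oate (3R,5S,9S,10R), via potassium enolate 8 (not isolated)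
Conditions: KHMDS (1.1 equiv), THF, −78 °C; PhNTf2, −78 → 0 °C
Reagents that add atoms: N-phenylbis(trifluoromethanesulfonimide), O=S(=O)(N(c1ccccc1)S(=O)(=O)C(F)(F)F)C(F)(F)F; potassium bis(trimethylsilyl)amide, [K+].C[Si](C)(C)[N-][Si](C)(C)C (potassium of 8 only)
Why: Kinetic deprotonation of a 2-substituted cyclohexanone by a bulky amide base at −78 °C takes a C7 hydrogen rather than the C9 methine beside quaternary C10 or the less acidic C11 hydrogens of the ester, and O-sulfonylation of the enolate with the triflimide fixes the double bond at C7=C8 without touching C9.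

Step 7
Reactants: 9 methyl ent-3-benzoyloxy-8-(trifluoromethylsulfonyloxy)-13,14,15,16,17-pentanorlabd-7-en-12-oate
Product: 10 methyl ent-3-benzoyloxy-13,14,15,16-tetranorlabd-7-en-12-oate (3R,5S,9R,10S)
Conditions: MeZnCl, Pd(PPh3)4 (5 mol %), THF, 50 °C
Reagents that add atoms: methylzinc chloride, C[Zn]Cl
Why: Negishi cross-coupling of the alkenyl triflate with a methylzinc reagent puts C17 back on C8 with the alkene locked at C7=C8, and organozinc reagents leave both esters alone.

Step 8
Reactants: 10 methyl ent-3-benzoyloxy-13,14,15,16-tetranorlabd-7-en-12-oate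
Product: 11 ent-3-hydroxy-13,14,15,16-tetranorlabd-7-en-12-oic acid (3R,5S,9R,10S)
Conditions: KOH, MeOH/THF/H2O, 65 °C; then 1 M HCl, 0 °C, to pH 3
Reagents that add atoms: potassium hydroxide, [K+].[OH-]
Why: Saponification (BAc2) removes the methyl ester and the hindered C3 benzoate in one operation without breaking any bond at a stereocentre, and brief cold acidification avoids acid-catalysed lactonisation of the acid onto C8.

Step 9
Reactants: 11 ent-3-hydroxy-13,14,15,16-tetranorlabd-7-en-12-oic acid; 12 N-hydroxyphthalimide
Product: 13 1,3-dioxoisoindolin-2-yl ent-3-hydroxy-13,14,15,16-tetranorlabd-7-en-12-oate (3R,5S,9R,10S)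
Conditions: DIC, DMAP (5 mol %), CH2Cl2, 0 °C → rt, short silica plug, stored in the dark
Reagents that add atoms: N-hydroxyphthalimide (12), O=C1c2ccccc2C(=O)N1O
Why: Carbodiimide coupling of the Steglich type works because the acidic N–OH nucleophile intercepts the O-acylisourea far faster than the C3 alcohol, which is shielded by the C4 gem-dimethyl group.

Step 10
Reactants: 13 1,3-dioxoisoindolin-2-yl ent-3-hydroxy-13,14,15,16-tetranorlabd-7-en-12-oate; 14 isoprene; 15 30-hydroxytriacontanoic acid
Product: 16 (13E)-ent-3-hydroxylabda-7,13-dien-15-yl 30-hydroxytriacontanoate (3R,5S,9R,10S), CNP0303636.1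
Conditions: Pd(PPh3)4 (5 mol %), Xantphos (6 mol %), 14 (20 equiv), 15 (1.5 equiv), no base, PhCF3/THF (4:1), 45 °C, 450 nm LEDs, sealed tube, Ar; AgNO3–SiO2 chromatography
Reagents that add atoms: isoprene (14), C=CC(C)=C; 30-hydroxytriacontanoic acid (15), OCCCCCCCCCCCCCCCCCCCCCCCCCCCCCC(=O)O
Why: Proposed new method: photoexcited Pd(0) reduces the N-acyloxyphthalimide 13 by single-electron transfer, N–O cleavage and loss of CO2 leave the primary C11 radical and Pd(I), the radical adds to the CH2 terminus of isoprene that adjoins the methyl-bearing carbon (C11–C12 bond), the allyl radical recombines with Pd(I), and the carboxylate of 15 opens the π-allylpalladium(II) cation at its unsubstituted terminus (C15–O bond) and returns Pd(0). The closest known reaction types are the visible-light Pd-catalysed 1,4-aminoalkylation of 1,3-dienes, in which such esters supply both the alkyl radical and the imide nucleophile, the related three-component 1,4-carbofunctionalisation with alkyl halides, and Tsuji–Trost substitution by carboxylates; the diversion of the decarboxylative variant to an external carboxylate is what is new. Because the liberated phthalimide anion is itself a good π-allyl nucleophile, 15 is added as the free acid without any base: the more acidic CO2H protonates the imide anion, which is parked as sparingly soluble N–H phthalimide, carboxylate exists only as the counter-ion of cationic palladium, and the active ester, the hindered C3–OH and the ω-OH never see a basic medium. No ring closes and no stereocentre is created, and C3, C5, C9 and C10 are remote from the reacting centres. The step needs radical attack at the terminus that gives the methyl-stabilised tertiary allyl radical, 1,4- rather than 1,2-capture (palladium directs the nucleophile to the CH2 terminus and a tertiary allylic ester formed in error re-ionises readily) and E geometry, which is inherited from the s-trans conformer of isoprene and held by the slow syn/anti exchange at a fully substituted allyl terminus. The C11 radical is a cyclohex-2-enylmethyl radical whose 3-exo closure onto C8 is slow and reverts to the same radical, so the large excess of isoprene should outrun it, and irradiation ends at full conversion of 13 so that re-ionisation of 16 cannot drain it to the N-allyl imide or the Z isomer.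

**Compound list**

1 | andrographolide | C[C@@]12CC[C@H]([C@@]([C@H]1CCC(=C)[C@H]2C/C=C/3\[C@@H](COC3=O)O)(C)CO)O | starting material
2 | ent-3,19-dihydroxy-8-oxo-13,14,15,16,17-pentanorlabdan-12-al (3R,4R,5S,9S,10R) | O=C1CC[C@@H]2[C@](C)(CO)[C@H](O)CC[C@@]2(C)[C@@H]1CC=O | intermediate
3 | ent-3,19-dihydroxy-8-oxo-13,14,15,16,17-pentanorlabdan-12-oic acid (3R,4R,5S,9S,10R) | O=C1CC[C@@H]2[C@](C)(CO)[C@H](O)CC[C@@]2(C)[C@@H]1CC(=O)O | intermediate
4 | methyl ent-3,19-dihydroxy-8-oxo-13,14,15,16,17-pentanorlabdan-12-oate (3R,4R,5S,9S,10R) | O=C1CC[C@@H]2[C@](C)(CO)[C@H](O)CC[C@@]2(C)[C@@H]1CC(=O)OC | intermediate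
5 | methyl ent-3-hydroxy-19-iodo-8-oxo-13,14,15,16,17-pentanorlabdan-12-oate (3R,4S,5S,9S,10R) | O=C1CC[C@@H]2[C@](C)(CI)[C@H](O)CC[C@@]2(C)[C@@H]1CC(=O)OC | intermediate
6 | methyl ent-3-hydroxy-8-oxo-13,14,15,16,17-pentanorlabdan-12-oate (3R,5S,9S,10R) | O=C1CC[C@@H]2C(C)(C)[C@H](O)CC[C@@]2(C)[C@@H]1CC(=O)OC | intermediate
7 | methyl ent-3-benzoyloxy-8-oxo-13,14,15,16,17-pentanorlabdan-12-oate (3R,5S,9S,10R) | O=C1CC[C@@H]2C(C)(C)[C@H](OC(=O)c3ccccc3)CC[C@@]2(C)[C@@H]1CC(=O)OC | intermediate
8 | potassium C7=C8 enolate of 7 | [K+].[O-]C1=CC[C@@H]2C(C)(C)[C@H](OC(=O)c3ccccc3)CC[C@@]2(C)[C@@H]1CC(=O)OC | intermediate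
9 | methyl ent-3-benzoyloxy-8-(trifluoromethylsulfonyloxy)-13,14,15,16,17-pentanorlabd-7-en-12-oate (3R,5S,9S,10R) | O=S(=O)(OC1=CC[C@@H]2C(C)(C)[C@H](OC(=O)c3ccccc3)CC[C@@]2(C)[C@@H]1CC(=O)OC)C(F)(F)F | intermediate
10 | methyl ent-3-benzoyloxy-13,14,15,16-tetranorlabd-7-en-12-oate (3R,5S,9R,10S) | CC1=CC[C@@H]2C(C)(C)[C@H](OC(=O)c3ccccc3)CC[C@@]2(C)[C@@H]1CC(=O)OC | intermediate
11 | ent-3-hydroxy-13,14,15,16-tetranorlabd-7-en-12-oic acid (3R,5S,9R,10S) | CC1=CC[C@@H]2C(C)(C)[C@H](O)CC[C@@]2(C)[C@@H]1CC(=O)O | intermediate
12 | N-hydroxyphthalimide | O=C1c2ccccc2C(=O)N1O | starting material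
13 | 1,3-dioxoisoindolin-2-yl ent-3-hydroxy-13,14,15,16-tetranorlabd-7-en-12-oate (3R,5S,9R,10S) | CC1=CC[C@@H]2C(C)(C)[C@H](O)CC[C@@]2(C)[C@@H]1CC(=O)ON1C(=O)c2ccccc2C1=O | intermediate
14 | isoprene | C=CC(C)=C | starting material
15 | 30-hydroxytriacontanoic acid | OCCCCCCCCCCCCCCCCCCCCCCCCCCCCCC(=O)O | starting material
16 | (13E)-ent-3-hydroxylabda-7,13-dien-15-yl 30-hydroxytriacontanoate (3R,5S,9R,10S), CNP0303636.1 | CC1=CC[C@@H]2C(C)(C)[C@H](O)CC[C@@]2(C)[C@@H]1CC/C(C)=C/COC(=O)CCCCCCCCCCCCCCCCCCCCCCCCCCCCCO | target

**Totals**

Total step count: 10.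
Longest linear sequence: 10 steps (1 → 16); 12, 14 and 15 are bought and enter directly.

**Steps most likely to fail**

Step 10. Several things may go wrong:
- radical addition to the other terminus of isoprene;
- capture of the π-allyl complex by the imide instead of the carboxylate;
- erosion of the E geometry through repeated ionisation;
- β-hydride loss to a diene;
- palladium hydride addition of the acid to isoprene in the dark;
- a difficult separation of very similar waxy isomers.

The fallback uses known chemistry only, sets out from 10 and comes back at 16. LiAlH4 in THF reduces the methyl ester and removes the benzoate to give ent-13,14,15,16-tetranorlabd-7-ene-3,12-diol F1. Appel iodination (I2, PPh3, imidazole, CH2Cl2, 0 °C) of the unhindered primary alcohol gives ent-12-iodo-13,14,15,16-tetranorlabd-7-en-3-ol F2. Excess lithium acetylide–ethylenediamine in DMSO displaces iodide to give ent-15,16-dinorlabd-7-en-13-yn-3-ol F3. Zirconium-catalysed Negishi carboalumination (Me3Al, Cp2ZrCl2, CH2Cl2), then n-BuLi and paraformaldehyde, gives (13E)-ent-labda-7,13-diene-3,15-diol F4; here syn addition across the alkyne fixes the E geometry. MsCl, LiCl and 2,4,6-collidine in DMF at 0 °C convert only the primary allylic alcohol into (13E)-ent-15-chlorolabda-7,13-dien-3-ol F5. The caesium carboxylate of 15 (Cs2CO3, DMF/THF, 50 °C) then displaces chloride by SN2 to give 16, again without protection of the ω-hydroxyl.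

Step 3. The displacement at the axial neopentyl C19, which sits 1,3-diaxial to C20, may be slow. The C3 alcohol would then be activated in competition, and ring A would suffer elimination or contraction. The fallback sets out from 4 and comes back at 7. Benzaldehyde dimethyl acetal with catalytic CSA ties both oxygens into methyl ent-3,19-O-benzylidene-3,19-dihydroxy-8-oxo-13,14,15,16,17-pentanorlabdan-12-oate (phenyl equatorial) F6. Hanessian–Hullar opening (NBS, BaCO3, PhCl, reflux) passes through the cyclic benzoxonium ion, sends bromide to the primary carbon and leaves the benzoate on O3. This gives methyl ent-3-benzoyloxy-19-bromo-8-oxo-13,14,15,16,17-pentanorlabdan-12-oate F7, and n-Bu3SnH/AIBN then gives 7. The C3 oxygen can no longer be turned into a leaving group, and the separate benzoylation is saved.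

Step 6. Kinetic control may be lost through proton exchange between the enolate and unreacted ketone, or deprotonation at C11 may compete. Either would put the double bond in the wrong place. The fallback sets out from 7 and comes back at 10. LDA added to 7 in the presence of TMSCl (in situ quench, THF, −78 °C) traps the C7 enolate as it forms. The product is methyl ent-3-benzoyloxy-8-(trimethylsilyloxy)-13,14,15,16,17-pentanorlabd-7-en-12-oate F8, which can be purified and whose regiochemistry can be checked. Nonafluorobutanesulfonyl fluoride with catalytic fluoride converts it, with the double bond held in place, into methyl ent-3-benzoyloxy-8-(nonafluorobutylsulfonyloxy)-13,14,15,16,17-pentanorlabd-7-en-12-oate F9. The Negishi methylation of step 7 then gives 10.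

**Further compounds**

F1 | step 10 | ent-13,14,15,16-tetranorlabd-7-ene-3,12-diol | CC1=CC[C@@H]2C(C)(C)[C@H](O)CC[C@@]2(C)[C@@H]1CCO
F2 | step 10 | ent-12-iodo-13,14,15,16-tetranorlabd-7-en-3-ol | CC1=CC[C@@H]2C(C)(C)[C@H](O)CC[C@@]2(C)[C@@H]1CCI
F3 | step 10 | ent-15,16-dinorlabd-7-en-13-yn-3-ol | CC1=CC[C@@H]2C(C)(C)[C@H](O)CC[C@@]2(C)[C@@H]1CCC#C
F4 | step 10 | (13E)-ent-labda-7,13-diene-3,15-diol | CC1=CC[C@@H]2C(C)(C)[C@H](O)CC[C@@]2(C)[C@@H]1CC/C(C)=C/CO
F5 | step 10 | (13E)-ent-15-chlorolabda-7,13-dien-3-ol | CC1=CC[C@@H]2C(C)(C)[C@H](O)CC[C@@]2(C)[C@@H]1CC/C(C)=C/CCl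
F6 | step 3 | methyl ent-3,19-O-benzylidene-3,19-dihydroxy-8-oxo-13,14,15,16,17-pentanorlabdan-12-oate (phenyl equatorial) | O=C1CC[C@@H]2[C@]3(C)CO[C@@H](c4ccccc4)O[C@@H]3CC[C@@]2(C)[C@@H]1CC(=O)OC
F7 | step 3 | methyl ent-3-benzoyloxy-19-bromo-8-oxo-13,14,15,16,17-pentanorlabdan-12-oate | O=C1CC[C@@H]2[C@](C)(CBr)[C@H](OC(=O)c3ccccc3)CC[C@@]2(C)[C@@H]1CC(=O)OC
F8 | step 6 | methyl ent-3-benzoyloxy-8-(trimethylsilyloxy)-13,14,15,16,17-pentanorlabd-7-en-12-oate | C[Si](C)(C)OC1=CC[C@@H]2C(C)(C)[C@H](OC(=O)c3ccccc3)CC[C@@]2(C)[C@@H]1CC(=O)OC
F9 | step 6 | methyl ent-3-benzoyloxy-8-(nonafluorobutylsulfonyloxy)-13,14,15,16,17-pentanorlabd-7-en-12-oate | O=S(=O)(OC1=CC[C@@H]2C(C)(C)[C@H](OC(=O)c3ccccc3)CC[C@@]2(C)[C@@H]1CC(=O)OC)C(F)(F)C(F)(F)C(F)(F)C(F)(F)F
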